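## Retrosynthetic overview

1. Target ⇐ BCl3 cleavage of two aryl isopropyl ethers ⇐ MnO2 oxidation of an allylic/benzylic alcohol (free CH2OH tolerated).
2. That alcohol ⇐ 1,3-carbonyl transposition of a tetralone aldol adduct (silylate, reduce C1=O, dehydrate, desilylate).
3. Aldol adduct ⇐ intermolecular lithium-enolate aldol of an (R)-3-(silyloxymethyl)-1-tetralone with O-isopropylvanillin (key C–C bond, joins the two aryl halves).
4. Tetralone (the only ring built) ⇐ intramolecular Friedel–Crafts acylation para to OMe ⇐ Evans alkylation with tert-butyl bromoacetate (sets the single stereocentre).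
5. Both aryl units ⇐ vanillin (O-isopropylation; Doebner homologation and hydrogenation for the propanoic acid).

Assumption: the stereocentre in the target SMILES is (R) (C3 of the 3,4-dihydronaphthalene); stereocentres created in steps 10 and 12 are destroyed in steps 13 and 15, so compounds 18–23 are carried as diastereomer mixtures and their SMILES define only the permanent centre.

## Route

Step 1
Reactants: 1 vanillin (4-hydroxy-3-methoxybenzaldehyde)
Product: 2 4-isopropoxy-3-methoxybenzaldehyde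
Conditions: 2-bromopropane (1.5 equiv), K2CO3 (2 equiv), DMF, 70 °C
Reagents that add atoms: 2-bromopropane CC(C)Br
Why: Williamson ether synthesis (SN2 alkylation of the phenoxide); the isopropyl ether survives H2/Pd, strong acid, enolate bases, hydride and fluoride and is later removed beside OMe by BCl3.

Step 2
Reactants: 2 4-isopropoxy-3-methoxybenzaldehyde; 3 malonic acid
Product: 4 (E)-3-(4-isopropoxy-3-methoxyphenyl)prop-2-enoic acid
Conditions: pyridine, piperidine (cat.), 100 °C
Reagents that add atoms: none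
Why: Knoevenagel–Doebner condensation with in situ decarboxylation gives the E-cinnamic acid reliably from an aryl aldehyde.

Step 3
Reactants: 4 (E)-3-(4-isopropoxy-3-methoxyphenyl)prop-2-enoic acid
Product: 5 3-(4-isopropoxy-3-methoxyphenyl)propanoic acid
Conditions: H2 (1 atm), 10% Pd/C, EtOAc, rt
Reagents that add atoms: none
Why: catalytic hydrogenation saturates the conjugated C=C while the alkyl aryl ethers and the acid are untouched.

Step 4
Reactants: 5 3-(4-isopropoxy-3-methoxyphenyl)propanoic acid; 6 (S)-4-benzyl-1,3-oxazolidin-2-one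
Product: 8 (S)-4-benzyl-3-[3-(4-isopropoxy-3-methoxyphenyl)propanoyl]-1,3-oxazolidin-2-one, via mixed pivalic anhydride 7 (not isolated)
Conditions: PivCl (1.1 equiv), Et3N (2.5 equiv), THF, −20 °C; then LiCl (1.1 equiv), 6, −20 °C → rt
Reagents that add atoms: none
Why: N-acylation of the Evans auxiliary through the mixed pivalic anhydride, which the LiCl/Et3N-activated oxazolidinone attacks selectively at the unhindered acyl carbon.

Step 5
Reactants: 8 (S)-4-benzyl-3-[3-(4-isopropoxy-3-methoxyphenyl)propanoyl]-1,3-oxazolidin-2-one; 9 tert-butyl bromoacetate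
Product: 11 tert-butyl (R)-4-[(S)-4-benzyl-2-oxo-1,3-oxazolidin-3-yl]-3-(4-isopropoxy-3-methoxybenzyl)-4-oxobutanoate, via sodium Z-enolate 10 (not isolated)
Conditions: NaHMDS (1.1 equiv), THF, −78 °C; then 9 (3 equiv), −78 → −40 °C
Reagents that add atoms: none
Why: Evans asymmetric alkylation: the chelated Z-enolate is alkylated on the face opposite the auxiliary's benzyl group, setting the new stereocentre as (R) (dr typically ≥ 95:5, minor isomer removed by chromatography).

Step 6
Reactants: 11 tert-butyl (R)-4-[(S)-4-benzyl-2-oxo-1,3-oxazolidin-3-yl]-3-(4-isopropoxy-3-methoxybenzyl)-4-oxobutanoate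
Product: 12 tert-butyl (R)-3-(hydroxymethyl)-4-(4-isopropoxy-3-methoxyphenyl)butanoate
Conditions: LiBH4 (1.2 equiv), H2O (1.1 equiv), Et2O, 0 °C
Reagents that add atoms: none
Why: chemoselective hydride reduction of the activated exocyclic imide carbonyl (reductive auxiliary cleavage) leaves the hindered tert-butyl ester and the stereocentre intact.

Step 7
Reactants: 12 tert-butyl (R)-3-(hydroxymethyl)-4-(4-isopropoxy-3-methoxyphenyl)butanoate
Product: 13 tert-butyl (R)-3-{[(tert-butyldiphenylsilyl)oxy]methyl}-4-(4-isopropoxy-3-methoxyphenyl)butanoate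
Conditions: TBDPSCl (1.1 equiv), imidazole (2 equiv), DMF, 0 °C → rt
Reagents that add atoms: tert-butyl(chloro)diphenylsilane CC(C)(C)[Si](Cl)(c1ccccc1)c1ccccc1
Why: silyl ether formation on the primary alcohol blocks lactonisation onto the ester and gives the most acid-stable common silyl ether for the next two steps.

Step 8
Reactants: 13 tert-butyl (R)-3-{[(tert-butyldiphenylsilyl)oxy]methyl}-4-(4-isopropoxy-3-methoxyphenyl)butanoate
Product: 14 (R)-3-{[(tert-butyldiphenylsilyl)oxy]methyl}-4-(4-isopropoxy-3-methoxyphenyl)butanoic acid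
Conditions: TFA/CH2Cl2 (1:4), 0 °C → rt; evaporate with toluene
Reagents that add atoms: none
Why: acidolysis of the tert-butyl ester (E1 loss of isobutene) frees the acid under conditions that a primary TBDPS ether and the aryl ethers tolerate.

Step 9
Reactants: 14 (R)-3-{[(tert-butyldiphenylsilyl)oxy]methyl}-4-(4-isopropoxy-3-methoxyphenyl)butanoic acid
Product: 16 (R)-3-{[(tert-butyldiphenylsilyl)oxy]methyl}-7-isopropoxy-6-methoxy-3,4-dihydronaphthalen-1(2H)-one, via mixed trifluoroacetic anhydride 15 (not isolated)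
Conditions: TFAA (2 equiv), CH2Cl2, 0 °C → rt
Reagents that add atoms: none
Why: intramolecular Friedel–Crafts acylation of the mixed anhydride closes the six-membered ring at the arene position para to OMe (the only accessible activated site ortho to the side chain) and leaves the β-stereocentre untouched.

Step 10 (key step)
Reactants: 16 (R)-3-{[(tert-butyldiphenylsilyl)oxy]methyl}-7-isopropoxy-6-methoxy-3,4-dihydronaphthalen-1(2H)-one; 2 4-isopropoxy-3-methoxybenzaldehyde
Product: 18 (3R)-3-{[(tert-butyldiphenylsilyl)oxy]methyl}-2-[hydroxy(4-isopropoxy-3-methoxyphenyl)methyl]-7-isopropoxy-6-methoxy-3,4-dihydronaphthalen-1(2H)-one, via lithium enolate 17 (not isolated)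
Conditions: LDA (1.1 equiv), THF, −78 °C; then 2 (1.2 equiv), −78 °C; AcOH quench at −78 °C
Reagents that add atoms: none
Why: directed aldol addition: the kinetic lithium enolate of 16 (one enolisable α-position only) adds to the non-enolisable aldehyde to forge the bond that unites the two aryl fragments; the aldehyde enters anti to the C3 substituent, the two new centres (C2, carbinol) need no control because both become sp2 later, and C3 is not touched.

Step 11
Reactants: 18 (3R)-3-{[(tert-butyldiphenylsilyl)oxy]methyl}-2-[hydroxy(4-isopropoxy-3-methoxyphenyl)methyl]-7-isopropoxy-6-methoxy-3,4-dihydronaphthalen-1(2H)-one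
Product: 19 (3R)-2-{[(tert-butyldimethylsilyl)oxy](4-isopropoxy-3-methoxyphenyl)methyl}-3-{[(tert-butyldiphenylsilyl)oxy]methyl}-7-isopropoxy-6-methoxy-3,4-dihydronaphthalen-1(2H)-one
Conditions: TBSOTf (1.3 equiv), 2,6-lutidine (2 equiv), CH2Cl2, −78 → 0 °C
Reagents that add atoms: tert-butyldimethylsilyl trifluoromethanesulfonate CC(C)(C)[Si](C)(C)OS(=O)(=O)C(F)(F)F
Why: O-silylation of the aldol hydroxyl under non-nucleophilic base stops retro-aldol and dehydration and differentiates this oxygen from the one made in step 12.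

Step 12
Reactants: 19 (3R)-2-{[(tert-butyldimethylsilyl)oxy](4-isopropoxy-3-methoxyphenyl)methyl}-3-{[(tert-butyldiphenylsilyl)oxy]methyl}-7-isopropoxy-6-methoxy-3,4-dihydronaphthalen-1(2H)-one
Product: 20 (3R)-2-{[(tert-butyldimethylsilyl)oxy](4-isopropoxy-3-methoxyphenyl)methyl}-3-{[(tert-butyldiphenylsilyl)oxy]methyl}-7-isopropoxy-6-methoxy-1,2,3,4-tetrahydronaphthalen-1-ol
Conditions: NaBH4 (2 equiv), CeCl3·7H2O (1 equiv), MeOH/THF, −20 → 0 °C
Reagents that add atoms: none
Why: Luche-type hydride reduction of the aryl ketone gives the benzylic alcohol under weakly basic conditions that avoid β-elimination and silyl migration; the new C1 centre is uncontrolled and is removed in step 13.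

Step 13
Reactants: 20 (3R)-2-{[(tert-butyldimethylsilyl)oxy](4-isopropoxy-3-methoxyphenyl)methyl}-3-{[(tert-butyldiphenylsilyl)oxy]methyl}-7-isopropoxy-6-methoxy-1,2,3,4-tetrahydronaphthalen-1-ol
Product: 22 (2R)-3-{[(tert-butyldimethylsilyl)oxy](4-isopropoxy-3-methoxyphenyl)methyl}-2-{[(tert-butyldiphenylsilyl)oxy]methyl}-6-isopropoxy-7-methoxy-1,2-dihydronaphthalene, via benzylic mesylate 21 (not isolated)
Conditions: MsCl (1.5 equiv), Et3N (4 equiv), CH2Cl2, 0 °C → rt; then DBU (3 equiv), rt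
Reagents that add atoms: none
Why: sulfonylation then β-elimination (E1/E2 dehydration): the p-methoxy-activated benzylic mesylate loses the only β-hydrogen (C2–H) to give the ring styrene, erasing the C1 and C2 centres, while the basic medium spares the acid-labile benzylic OTBS group and the permanent stereocentre.

Step 14
Reactants: 22 (2R)-3-{[(tert-butyldimethylsilyl)oxy](4-isopropoxy-3-methoxyphenyl)methyl}-2-{[(tert-butyldiphenylsilyl)oxy]methyl}-6-isopropoxy-7-methoxy-1,2-dihydronaphthalene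
Product: 23 [(3R)-3-(hydroxymethyl)-7-isopropoxy-6-methoxy-3,4-dihydronaphthalen-2-yl](4-isopropoxy-3-methoxyphenyl)methanol
Conditions: TBAF (4 equiv), AcOH (4 equiv), THF, rt; used crude
Reagents that add atoms: none
Why: fluoride-induced desilylation (Si–F bond formation) removes both silyl ethers in one buffered, non-acidic operation, so the ionisable allylic/benzylic alcohol does not transpose.

Step 15
Reactants: 23 [(3R)-3-(hydroxymethyl)-7-isopropoxy-6-methoxy-3,4-dihydronaphthalen-2-yl](4-isopropoxy-3-methoxyphenyl)methanol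
Product: 24 [(3R)-3-(hydroxymethyl)-7-isopropoxy-6-methoxy-3,4-dihydronaphthalen-2-yl](4-isopropoxy-3-methoxyphenyl)methanone
Conditions: activated MnO2 (20 equiv), CH2Cl2, rt
Reagents that add atoms: none
Why: MnO2 oxidation is selective for the allylic/benzylic secondary alcohol (both epimers converge on one ketone) and leaves the saturated primary alcohol alone; the C3 centre cannot enolise because the ketone's only α-carbon is the sp2 ring carbon.

Step 16
Reactants: 24 [(3R)-3-(hydroxymethyl)-7-isopropoxy-6-methoxy-3,4-dihydronaphthalen-2-yl](4-isopropoxy-3-methoxyphenyl)methanone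
Product: 25 [(3R)-7-hydroxy-3-(hydroxymethyl)-6-methoxy-3,4-dihydronaphthalen-2-yl](4-hydroxy-3-methoxyphenyl)methanone
Conditions: BCl3 (1 M in CH2Cl2, 6 equiv), CH2Cl2, −78 → 0 °C; then H2O
Reagents that add atoms: none
Why: Lewis-acid ether cleavage: BCl3 dealkylates the secondary (isopropyl) aryl ethers by SN1-type C–O scission much faster than the methyl ethers at ≤ 0 °C, releasing both phenols without touching the enone or the stereocentre.

## Compound list

1 | vanillin (4-hydroxy-3-methoxybenzaldehyde) | COc1cc(C=O)ccc1O | starting material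
2 | 4-isopropoxy-3-methoxybenzaldehyde | COc1cc(C=O)ccc1OC(C)C | intermediate
3 | malonic acid | OC(=O)CC(O)=O | starting material
4 | (E)-3-(4-isopropoxy-3-methoxyphenyl)prop-2-enoic acid | COc1cc(/C=C/C(O)=O)ccc1OC(C)C | intermediate
5 | 3-(4-isopropoxy-3-methoxyphenyl)propanoic acid | COc1cc(CCC(O)=O)ccc1OC(C)C | intermediate
6 | (S)-4-benzyl-1,3-oxazolidin-2-one | O=C1N[C@@H](Cc2ccccc2)CO1 | starting material
7 | mixed anhydride of 5 with pivalic acid (not isolated) | COc1cc(CCC(=O)OC(=O)C(C)(C)C)ccc1OC(C)C | intermediate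
8 | (S)-4-benzyl-3-[3-(4-isopropoxy-3-methoxyphenyl)propanoyl]-1,3-oxazolidin-2-one | COc1cc(CCC(=O)N2[C@@H](Cc3ccccc3)COC2=O)ccc1OC(C)C | intermediate
9 | tert-butyl bromoacetate | CC(C)(C)OC(=O)CBr | starting material
10 | sodium (Z)-enolate of 8 (not isolated) | COc1cc(C/C=C(\[O-])N2[C@@H](Cc3ccccc3)COC2=O)ccc1OC(C)C.[Na+] | intermediate
11 | tert-butyl (R)-4-[(S)-4-benzyl-2-oxo-1,3-oxazolidin-3-yl]-3-(4-isopropoxy-3-methoxybenzyl)-4-oxobutanoate | COc1cc(C[C@H](CC(=O)OC(C)(C)C)C(=O)N2[C@@H](Cc3ccccc3)COC2=O)ccc1OC(C)C | intermediate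
12 | tert-butyl (R)-3-(hydroxymethyl)-4-(4-isopropoxy-3-methoxyphenyl)butanoate | COc1cc(C[C@H](CC(=O)OC(C)(C)C)CO)ccc1OC(C)C | intermediate
13 | tert-butyl (R)-3-{[(tert-butyldiphenylsilyl)oxy]methyl}-4-(4-isopropoxy-3-methoxyphenyl)butanoate | COc1cc(C[C@H](CC(=O)OC(C)(C)C)CO[Si](c2ccccc2)(c2ccccc2)C(C)(C)C)ccc1OC(C)C | intermediate
14 | (R)-3-{[(tert-butyldiphenylsilyl)oxy]methyl}-4-(4-isopropoxy-3-methoxyphenyl)butanoic acid | COc1cc(C[C@H](CC(O)=O)CO[Si](c2ccccc2)(c2ccccc2)C(C)(C)C)ccc1OC(C)C | intermediate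
15 | mixed anhydride of 14 with trifluoroacetic acid (not isolated) | COc1cc(C[C@H](CC(=O)OC(=O)C(F)(F)F)CO[Si](c2ccccc2)(c2ccccc2)C(C)(C)C)ccc1OC(C)C | intermediate
16 | (R)-3-{[(tert-butyldiphenylsilyl)oxy]methyl}-7-isopropoxy-6-methoxy-3,4-dihydronaphthalen-1(2H)-one | COc1cc2c(cc1OC(C)C)C(=O)C[C@H](CO[Si](c3ccccc3)(c3ccccc3)C(C)(C)C)C2 | intermediate
17 | lithium enolate of 16 (not isolated) | COc1cc2c(cc1OC(C)C)C([O-])=C[C@H](CO[Si](c3ccccc3)(c3ccccc3)C(C)(C)C)C2.[Li+] | intermediate
18 | (3R)-3-{[(tert-butyldiphenylsilyl)oxy]methyl}-2-[hydroxy(4-isopropoxy-3-methoxyphenyl)methyl]-7-isopropoxy-6-methoxy-3,4-dihydronaphthalen-1(2H)-one (2,3-trans expected as major; both carbinol epimers) | COc1cc2c(cc1OC(C)C)C(=O)C(C(O)c1ccc(OC(C)C)c(OC)c1)[C@H](CO[Si](c3ccccc3)(c3ccccc3)C(C)(C)C)C2 | intermediate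
19 | O-TBS ether of 18 at the carbinol oxygen | COc1cc2c(cc1OC(C)C)C(=O)C(C(O[Si](C)(C)C(C)(C)C)c1ccc(OC(C)C)c(OC)c1)[C@H](CO[Si](c3ccccc3)(c3ccccc3)C(C)(C)C)C2 | intermediate
20 | (3R)-2-{[(tert-butyldimethylsilyl)oxy](4-isopropoxy-3-methoxyphenyl)methyl}-3-{[(tert-butyldiphenylsilyl)oxy]methyl}-7-isopropoxy-6-methoxy-1,2,3,4-tetrahydronaphthalen-1-ol (diastereomer mixture at C1, C2, carbinol) | COc1cc2c(cc1OC(C)C)C(O)C(C(O[Si](C)(C)C(C)(C)C)c1ccc(OC(C)C)c(OC)c1)[C@H](CO[Si](c3ccccc3)(c3ccccc3)C(C)(C)C)C2 | intermediate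
21 | C1 methanesulfonate of 20 (not isolated) | COc1cc2c(cc1OC(C)C)C(OS(C)(=O)=O)C(C(O[Si](C)(C)C(C)(C)C)c1ccc(OC(C)C)c(OC)c1)[C@H](CO[Si](c3ccccc3)(c3ccccc3)C(C)(C)C)C2 | intermediate
22 | (2R)-3-{[(tert-butyldimethylsilyl)oxy](4-isopropoxy-3-methoxyphenyl)methyl}-2-{[(tert-butyldiphenylsilyl)oxy]methyl}-6-isopropoxy-7-methoxy-1,2-dihydronaphthalene (both carbinol epimers) | COc1cc(C(O[Si](C)(C)C(C)(C)C)C2=Cc3cc(OC(C)C)c(OC)cc3C[C@H]2CO[Si](c4ccccc4)(c4ccccc4)C(C)(C)C)ccc1OC(C)C | intermediate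
23 | [(3R)-3-(hydroxymethyl)-7-isopropoxy-6-methoxy-3,4-dihydronaphthalen-2-yl](4-isopropoxy-3-methoxyphenyl)methanol (both carbinol epimers) | COc1cc(C(O)C2=Cc3cc(OC(C)C)c(OC)cc3C[C@H]2CO)ccc1OC(C)C | intermediate
24 | [(3R)-3-(hydroxymethyl)-7-isopropoxy-6-methoxy-3,4-dihydronaphthalen-2-yl](4-isopropoxy-3-methoxyphenyl)methanone | COc1cc(C(=O)C2=Cc3cc(OC(C)C)c(OC)cc3C[C@H]2CO)ccc1OC(C)C | intermediate
25 | [(3R)-7-hydroxy-3-(hydroxymethyl)-6-methoxy-3,4-dihydronaphthalen-2-yl](4-hydroxy-3-methoxyphenyl)methanone | COc1cc(C(=O)C2=Cc3cc(O)c(OC)cc3C[C@H]2CO)ccc1O | target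

## Step count and fallbacks

Total steps: 16. Longest linear sequence: 16 steps (1 → 25); aldehyde 2 from step 1 is used twice (steps 2 and 10).

The three steps most likely to fail:

**Step 9 (Friedel–Crafts cyclisation with a silyl ether on board).** The risk is partial loss of the TBDPS group in the acidic steps 8–9, followed by lactonisation instead of ring closure. The fallback sets out from 12 and comes back at 16, carrying the alcohol through the acid chemistry as an acid-proof ester. Compound 12 is acylated with pivaloyl chloride/pyridine to tert-butyl (R)-4-(4-isopropoxy-3-methoxyphenyl)-3-[(pivaloyloxy)methyl]butanoate F1. TFA/CH2Cl2 then gives (R)-4-(4-isopropoxy-3-methoxyphenyl)-3-[(pivaloyloxy)methyl]butanoic acid F2. This is cyclised by direct protic cyclodehydration in Eaton's reagent (P2O5/MeSO3H, rt) to [(2R)-6-isopropoxy-7-methoxy-4-oxo-1,2,3,4-tetrahydronaphthalen-2-yl]methyl pivalate F3. NaOMe/MeOH methanolysis gives (R)-3-(hydroxymethyl)-7-isopropoxy-6-methoxy-3,4-dihydronaphthalen-1(2H)-one F4, and TBDPSCl/imidazole returns 16.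

**Step 13 (dehydration beside an ionisable benzylic silyl ether).** The risks are incomplete elimination of one C1/C2 diastereomer, or ionisation at the carbinol carbon once the alkene is in place. The fallback sets out from 18 and comes back at 23, replacing the reduce/dehydrate sequence with a Wharton 1,3-transposition. Aldol 18 is dehydrated under E1cB conditions (MsCl, Et3N, then DBU) to (R,E)-3-{[(tert-butyldiphenylsilyl)oxy]methyl}-7-isopropoxy-2-(4-isopropoxy-3-methoxybenzylidene)-6-methoxy-3,4-dihydronaphthalen-1(2H)-one F5. Weitz–Scheffer epoxidation (H2O2, NaOH, MeOH/THF, 0 °C) gives the spiro-epoxy ketone 3-{[(tert-butyldiphenylsilyl)oxy]methyl}-7-isopropoxy-3'-(4-isopropoxy-3-methoxyphenyl)-6-methoxy-3,4-dihydro-1H-spiro[naphthalene-2,2'-oxiran]-1-one F6. Hydrazine hydrate with catalytic AcOH in MeOH (Wharton reaction) moves the oxygen to the exocyclic carbon and the double bond into the ring, giving [(3R)-3-{[(tert-butyldiphenylsilyl)oxy]methyl}-7-isopropoxy-6-methoxy-3,4-dihydronaphthalen-2-yl](4-isopropoxy-3-methoxyphenyl)methanol F7. TBAF then gives 23.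

**Step 16 (BCl3 on the free hydroxy enone).** The risks are chloroborinate formation at the primary alcohol with addition across the Lewis-acid-activated enone, or partial demethylation. The fallback sets out from 24 and comes back at 25, with ordered deprotection on a masked alcohol. Compound 24 is acetylated (Ac2O, pyridine, DMAP) to [(2R)-6-isopropoxy-3-(4-isopropoxy-3-methoxybenzoyl)-7-methoxy-1,2-dihydronaphthalen-2-yl]methyl acetate F8. The isopropyl ethers are cleaved with AlCl3 (CH2Cl2, 0 °C) to [(2R)-6-hydroxy-3-(4-hydroxy-3-methoxybenzoyl)-7-methoxy-1,2-dihydronaphthalen-2-yl]methyl acetate F9. K2CO3/MeOH methanolysis of the acetate then gives 25.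

## Further compounds

F1 | step 9 | tert-butyl (R)-4-(4-isopropoxy-3-methoxyphenyl)-3-[(pivaloyloxy)methyl]butanoate | COc1cc(C[C@H](CC(=O)OC(C)(C)C)COC(=O)C(C)(C)C)ccc1OC(C)C
F2 | step 9 | (R)-4-(4-isopropoxy-3-methoxyphenyl)-3-[(pivaloyloxy)methyl]butanoic acid | COc1cc(C[C@H](CC(O)=O)COC(=O)C(C)(C)C)ccc1OC(C)C
F3 | step 9 | [(2R)-6-isopropoxy-7-methoxy-4-oxo-1,2,3,4-tetrahydronaphthalen-2-yl]methyl pivalate | COc1cc2c(cc1OC(C)C)C(=O)C[C@H](COC(=O)C(C)(C)C)C2
F4 | step 9 | (R)-3-(hydroxymethyl)-7-isopropoxy-6-methoxy-3,4-dihydronaphthalen-1(2H)-one | COc1cc2c(cc1OC(C)C)C(=O)C[C@H](CO)C2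
F5 | step 13 | (R,E)-3-{[(tert-butyldiphenylsilyl)oxy]methyl}-7-isopropoxy-2-(4-isopropoxy-3-methoxybenzylidene)-6-methoxy-3,4-dihydronaphthalen-1(2H)-one | COc1cc2c(cc1OC(C)C)C(=O)/C(=C/c1ccc(OC(C)C)c(OC)c1)[C@H](CO[Si](c3ccccc3)(c3ccccc3)C(C)(C)C)C2
F6 | step 13 | 3-{[(tert-butyldiphenylsilyl)oxy]methyl}-7-isopropoxy-3'-(4-isopropoxy-3-methoxyphenyl)-6-methoxy-3,4-dihydro-1H-spiro[naphthalene-2,2'-oxiran]-1-one (C3 as in 16; epoxide diastereomers) | COc1cc2c(cc1OC(C)C)C(=O)C1(OC1c1ccc(OC(C)C)c(OC)c1)[C@H](CO[Si](c3ccccc3)(c3ccccc3)C(C)(C)C)C2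
F7 | step 13 | [(3R)-3-{[(tert-butyldiphenylsilyl)oxy]methyl}-7-isopropoxy-6-methoxy-3,4-dihydronaphthalen-2-yl](4-isopropoxy-3-methoxyphenyl)methanol (both carbinol epimers) | COc1cc(C(O)C2=Cc3cc(OC(C)C)c(OC)cc3C[C@H]2CO[Si](c4ccccc4)(c4ccccc4)C(C)(C)C)ccc1OC(C)C
F8 | step 16 | [(2R)-6-isopropoxy-3-(4-isopropoxy-3-methoxybenzoyl)-7-methoxy-1,2-dihydronaphthalen-2-yl]methyl acetate | COc1cc(C(=O)C2=Cc3cc(OC(C)C)c(OC)cc3C[C@H]2COC(C)=O)ccc1OC(C)C
F9 | step 16 | [(2R)-6-hydroxy-3-(4-hydroxy-3-methoxybenzoyl)-7-methoxy-1,2-dihydronaphthalen-2-yl]methyl acetate | COc1cc(C(=O)C2=Cc3cc(O)c(OC)cc3C[C@H]2COC(C)=O)ccc1O
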